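**Strategy**

- Retrosynthesis: once the C8 methacrylate and the two silyl ethers are taken off, the C6–C7 bond and the lactone C12–O bond are cut in one retro-[2,3]-Wittig operation. This unfolds the ten-membered carbocycle and the γ-lactone into a thirteen-membered C6–O–C13 allyl ether. Further cuts are C7=C11 (olefination), O–C3 of the furanone, C3–C4 (Sonogashira), C1–C2 (acetylide on a Weinreb amide) and C11–C13 (alkylation).
- Enabling feature: C6 is both the oxygen-bearing fusion carbon of the α-methylene-γ-lactone (unit C6(O)–C7–C11(=C13H2)–C12=O on the ten-membered ring) and the ε-position of the furanone dienone C1(=O)–C2=C3–C4=C5. A C6 carbanion of the ether is therefore within reach of a base, and its [2,3]-shift onto C7 writes exactly the homoallylic C6–O/C11=C13 pattern.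
- Forward: a west piece (C4–C6, C15, C11–C13; vinyl iodide plus phosphonate) and an east piece (C1–C3, C7–C10, C14; alkyne) are joined at C3–C4. The rings arise in the order furanone (O–C3), thirteen-membered ether ring (C7=C11), then ten-membered carbocycle and lactone together.
- Stereochemistry: C8 is bought with the (S)-lactone from the chiral pool. C10 is set by enolate hydroxylation anti to the C8 side chain. C6 and C7 are set in the ring contraction by C8 and by the enoate geometry of the Still–Gennari step. The C4=C5 geometry stems from the trans-hydroalumination/iodination.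

Key step: step 17

Remark: atoms carry germacrane numbers (C1 ketone; C2=C3 and the C3–O–C10 bridge of the furanone; C4=C5 with C15 on C4; C6 and C7 at the lactone fusion; C8 ester carbon; C11=C13 with C12 the lactone carbonyl; C14 methyl on C10), and the phosphonate carbon of the west piece is carried as a mixture of epimers because it becomes sp2 in step 16.

**Route**

Step 1
Reactants: 1 2-butyne-1,4-diol
Product: 2 4-(tert-butyldiphenylsilyloxy)but-2-yn-1-ol
Conditions: NaH (1.0 equiv), THF, 0 °C to rt; then TBDPSCl (1.0 equiv), rt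
Reagents that add atoms: tert-butyl(chloro)diphenylsilane, CC(C)(C)[Si](Cl)(c1ccccc1)c1ccccc1
Why: Monosilylation of a symmetrical diol (silyl ether formation) through its monosodium alkoxide, formed with one equivalent of NaH, should leave the C6 hydroxyl free.

Step 2
Reactants: 2 4-(tert-butyldiphenylsilyloxy)but-2-yn-1-ol
Product: 3 (Z)-4-(tert-butyldiphenylsilyloxy)-3-iodobut-2-en-1-ol
Conditions: NaAlH2(OCH2CH2OMe)2, THF, 0 °C; EtOAc; then I2, −78 to 0 °C
Reagents that add atoms: iodine, II
Why: Hydroxyl-directed trans-hydroalumination of the propargylic alcohol places aluminium on the distal alkyne carbon (C4) in a five-membered alkoxyalanate, and iodinolysis with retention gives the (Z)-3-iodoallylic alcohol, which fixes the C4=C5 geometry (C6 cis to the later C3).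

Step 3
Reactants: 3 (Z)-4-(tert-butyldiphenylsilyloxy)-3-iodobut-2-en-1-ol
Product: 4 tert-butyl{[(Z)-4-(chloromethoxy)-2-iodobut-2-en-1-yl]oxy}diphenylsilane (chloromethyl ether of 3)
Conditions: (CH2O)n, Me3SiCl, CH2Cl2, 0 °C to rt; volatiles removed, used crude
Reagents that add atoms: paraformaldehyde (as formaldehyde), C=O; chlorotrimethylsilane, C[Si](C)(C)Cl
Why: Chloromethylation of a primary alcohol with formaldehyde and Me3SiCl (hemiformal formation, then exchange of OH for Cl) is a standard entry to alkoxymethyl chlorides, should tolerate the vinyl iodide and the robust TBDPS ether, and brings in C13.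

Step 4
Reactants: 4 chloromethyl ether of 3; 5 methyl bis(2,2,2-trifluoroethyl)phosphonoacetate
Product: 6 methyl 2-[bis(2,2,2-trifluoroethoxy)phosphoryl]-3-{[(Z)-4-(tert-butyldiphenylsilyloxy)-3-iodobut-2-en-1-yl]oxy}propanoate (racemic at the phosphonate carbon)
Conditions: 5 (1.3 equiv), NaH, THF, 0 °C; then 4, −20 to 0 °C
Reagents that add atoms: none
Why: C-Alkylation of the sodium enolate of the phosphonoacetate with an α-chloro ether (alkylation of a stabilised carbanion, as with benzyl chloromethyl ether) forms C11–C13 without any free alkoxide that could exchange the trifluoroethyl esters on phosphorus, and the excess of 5 suppresses double alkylation.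

Step 5
Reactants: 7 (S)-5-(trityloxymethyl)dihydrofuran-2(3H)-one
Product: 8 (3R,5S)-3-methyl-5-(trityloxymethyl)dihydrofuran-2(3H)-one
Conditions: LiN(iPr)2, THF, −78 °C; MeI, −78 to −40 °C
Reagents that add atoms: iodomethane, CI
Why: Alkylation of the lactone lithium enolate with MeI (C14) takes place trans to the bulky trityloxymethyl group by 1,3-induction, although this centre is planarised again in step 6 so that the isomer ratio is immaterial.

Step 6
Reactants: 8 (3R,5S)-3-methyl-5-(trityloxymethyl)dihydrofuran-2(3H)-one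
Product: 9 (3R,5S)-3-hydroxy-3-methyl-5-(trityloxymethyl)dihydrofuran-2(3H)-one
Conditions: KN(SiMe3)2, THF, −78 °C; 2-(phenylsulfonyl)-3-phenyloxaziridine, −78 °C; aq NH4Cl
Reagents that add atoms: 2-(phenylsulfonyl)-3-phenyloxaziridine, O=S(=O)(c1ccccc1)N1OC1c1ccccc1
Why: Electrophilic hydroxylation of the tetrasubstituted potassium enolate (Davis oxidation) should deliver oxygen to the face trans to the trityloxymethyl group, which sets C10 as (R) with the methyl group cis to the side chain.

Step 7
Reactants: 9 (3R,5S)-3-hydroxy-3-methyl-5-(trityloxymethyl)dihydrofuran-2(3H)-one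
Product: 10 (2R,4S)-2,4-dihydroxy-N-methoxy-N,2-dimethyl-5-(trityloxy)pentanamide
Conditions: MeNHOMe·HCl, AlMe3, CH2Cl2, 0 °C to rt; aq potassium sodium tartrate; used at once
Reagents that add atoms: N,O-dimethylhydroxylamine hydrochloride, CNOC.Cl
Why: Weinreb aminolysis of the lactone with the aluminium amide formed in the flask opens the ring at the acyl C–O bond, leaves both stereocentres untouched and frees the C8 hydroxyl.

Step 8
Reactants: 10 (2R,4S)-2,4-dihydroxy-N-methoxy-N,2-dimethyl-5-(trityloxy)pentanamide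
Product: 11 (2R,4S)-4-(tert-butyldimethylsilyloxy)-2-hydroxy-N-methoxy-N,2-dimethyl-5-(trityloxy)pentanamide
Conditions: TBSCl, imidazole, DMF, 0 °C to rt
Reagents that add atoms: tert-butyl(chloro)dimethylsilane, CC(C)(C)[Si](C)(C)Cl
Why: Silyl ether formation with TBSCl and imidazole is selective for the secondary C8 hydroxyl over the hindered tertiary C10 hydroxyl and blocks relactonisation.

Step 9
Reactants: 11 (2R,4S)-4-(tert-butyldimethylsilyloxy)-2-hydroxy-N-methoxy-N,2-dimethyl-5-(trityloxy)pentanamide; 12 ethynylmagnesium bromide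
Product: 13 (4R,6S)-6-(tert-butyldimethylsilyloxy)-4-hydroxy-4-methyl-7-(trityloxy)hept-1-yn-3-one
Conditions: 12 (4 equiv), THF, −20 to 0 °C; aq NH4Cl, 0 °C
Reagents that add atoms: none
Why: In this Weinreb ketone synthesis the first equivalent of the alkynyl Grignard reagent deprotonates the tertiary hydroxyl and the next adds once to give a chelated tetrahedral intermediate that collapses to the ynone only on work-up, forming C1–C2.

Step 10
Reactants: 13 (4R,6S)-6-(tert-butyldimethylsilyloxy)-4-hydroxy-4-methyl-7-(trityloxy)hept-1-yn-3-one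
Product: 14 (4R,6S)-6-(tert-butyldimethylsilyloxy)-4-methyl-7-(trityloxy)hept-1-yne-3,4-diol (both C3 epimers, C3 = C1 of the target)
Conditions: NaBH4, CeCl3·7H2O, MeOH, −78 to −40 °C
Reagents that add atoms: none
Why: Luche 1,2-reduction converts the base-sensitive terminal ynone into the propargylic alcohol needed for a clean copper-assisted coupling, and the C1 epimers are carried together because C1 is reoxidised in step 12.

Step 11
Reactants: 6 β-alkoxy phosphonate with vinyl iodide; 14 east alkyne diol
Product: 15 enyne diol phosphonate (C3–C4 coupled; (E) by descriptor, C6 cis to the alkyne)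
Conditions: PdCl2(PPh3)2 (5 mol%), CuI (10 mol%), Et3N, THF, rt
Reagents that add atoms: none
Why: Sonogashira coupling of the vinyl iodide with the terminal alkyne forms C3–C4 with retention of the alkene geometry and tolerates the free diol and the phosphonate.

Step 12
Reactants: 15 enyne diol phosphonate
Product: 16 α'-hydroxy enynone phosphonate (C1 ketone, free C10 hydroxyl)
Conditions: Dess–Martin periodinane, pyridine, CH2Cl2, 0 °C to rt
Reagents that add atoms: none
Why: Dess–Martin oxidation of the secondary propargylic alcohol gives the α'-hydroxy ynone and leaves the tertiary alcohol, the phosphonate and the ethers untouched.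

Step 13
Reactants: 16 α'-hydroxy enynone phosphonate
Product: 17 3(2H)-furanone phosphonate (C3–O–C10 bridge closed; C7 trityl ether, C8 TBS ether, C15 TBDPS ether)
Conditions: Ph3PAuNTf2 (5 mol%), toluene, rt
Reagents that add atoms: none
Why: Gold-catalysed cycloisomerisation of an α'-hydroxy ynone, by 5-endo-dig addition of the C10 hydroxyl to C3 of the gold-activated alkyne and protodeauration, gives the 3(2H)-furanone with C10 unchanged.

Step 14
Reactants: 17 3(2H)-furanone phosphonate
Product: 18 C7 primary alcohol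
Conditions: TsOH·H2O (10 mol%), MeOH/CH2Cl2, 0 °C
Reagents that add atoms: none
Why: Acid-catalysed methanolysis of the trityl ether (SN1 through the trityl cation) is much faster than cleavage of the secondary TBS and the primary TBDPS ether under these conditions.

Step 15
Reactants: 18 C7 primary alcohol
Product: 19 C7 aldehyde (seco aldehyde phosphonate)
Conditions: Dess–Martin periodinane, pyridine, CH2Cl2, 0 °C to rt; used at once
Reagents that add atoms: none
Why: Dess–Martin oxidation under buffered conditions should give the α-silyloxy aldehyde without epimerisation at C8.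

Step 16
Reactants: 19 C7 aldehyde
Product: 20 thirteen-membered furanone-bridged allyl ether with (Z)-enoate
Conditions: KN(SiMe3)2 (1.05 equiv), 18-crown-6, THF (0.001 M), −78 to −40 °C
Reagents that add atoms: none
Why: Intramolecular Still–Gennari olefination (Horner–Wadsworth–Emmons reaction of a bis(trifluoroethyl)phosphonate) under kinetic control should give the (Z)-enoate, with the ester cis to C8 and C13 trans to C8, and close the unstrained thirteen-membered ring, while complete carbanion formation at −78 °C should outrun loss of the β-alkoxide.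

Step 17
Reactants: 20 thirteen-membered furanone-bridged allyl ether
Product: 22 8-O-TBS-15-O-TBDPS-8-desacylgoyazensolide, via ring-contracted hydroxy ester 21 (not isolated)
Conditions: KN(SiMe3)2 (1.1 equiv), THF, −78 to −40 °C; then AcOH, −78 °C
Reagents that add atoms: none
Why: Proposed new method: KN(SiMe3)2 is expected to deprotonate C6, whose C–H bonds are the only ones conjugated with the C1 ketone (by way of C5=C4 and C3=C2; C10 carries no hydrogen and C15 is only cross-conjugated), and the far end of the resulting trienolate attacks C7 while the C13–O bond is given up, either as a [2,3]-sigmatropic shift over the five atoms C6, O, C13, C11 and C7 or, with the same outcome, as conjugate addition to the enoate and E1cB expulsion of the C6 oxygen from C13, so that alkoxide 21 results. The nearest known reaction types are [2,3]-Wittig ring contractions of thirteen-membered diallyl and allyl propargyl ethers to ten-membered homoallylic alcohols, [2,3]-Wittig shifts of enolates and the SN2' substitution of 2-(alkoxymethyl)acrylates by addition and elimination; new is that the migrating carbanion is the vinylogous (ε) terminus of a dienone enolate inside the ring. The ten-membered carbocycle thus closes by a 13-to-10 contraction within a preformed, unstrained macrocycle (the C6–C7 bond forms through a five-membered envelope, no head-to-tail cyclisation is needed), and the γ-lactone closes afterwards by 5-exo-trig acyl substitution in which the C6 alkoxide displaces methoxide at C12 and so traps the rearranged skeleton. C7 should be controlled by C8, because allylic 1,3-strain with the cis ester keeps H8 in the enoate plane and the ring, which continues from C8 through C9, brings C6 to the face of C7 away from the silyloxy group. C6 should be controlled by the C7=C11 geometry (C13 trans to C8), which in the envelope with C5 outside translates into the 6,7-anti relationship of the trans-fused lactone. The step needs C–C bond formation at C6 and not at C2 or C4 of the trienolate and no deprotonation elsewhere, and the substrate should secure this because only C6 reaches C7 in a five-membered array with a leaving group placed for SN2' departure, bonding from C2 would be a strained transannular closure, and the in-plane C8–H bond is poorly aligned for γ-deprotonation of the enoate.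

Step 18
Reactants: 22 8-O-TBS-15-O-TBDPS-8-desacylgoyazensolide
Product: 23 15-O-TBDPS-8-desacylgoyazensolide
Conditions: camphorsulfonic acid (0.3 equiv), MeOH/CH2Cl2, 0 °C to rt
Reagents that add atoms: none
Why: Acid-catalysed methanolysis of silyl ethers cleaves a TBS ether far faster than a TBDPS ether, which should free only the C8 hydroxyl.

Step 19
Reactants: 23 15-O-TBDPS-8-desacylgoyazensolide; 24 methacrylic anhydride
Product: 25 15-O-TBDPS-goyazensolide
Conditions: 24, DMAP, Et3N, CH2Cl2, 0 °C to rt
Reagents that add atoms: none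
Why: DMAP-catalysed acylation of the secondary C8 alcohol with the anhydride (nucleophilic acyl-transfer catalysis) installs the methacrylate with retention at C8.

Step 20
Reactants: 25 15-O-TBDPS-goyazensolide
Product: 26 goyazensolide
Conditions: HF·pyridine, pyridine, THF, 0 °C to rt
Reagents that add atoms: none
Why: Fluoride-mediated cleavage of the silyl ether with buffered HF·pyridine is non-basic and should spare the methacrylate, the exo-methylene lactone and the dienone.

**Compound list**

1 | 2-butyne-1,4-diol | OCC#CCO | starting material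
2 | 4-(tert-butyldiphenylsilyloxy)but-2-yn-1-ol | OCC#CCO[Si](c1ccccc1)(c1ccccc1)C(C)(C)C | intermediate
3 | (Z)-4-(tert-butyldiphenylsilyloxy)-3-iodobut-2-en-1-ol (C6 alcohol, C4 iodide, C15 silyl ether) | OC/C=C(\I)CO[Si](c1ccccc1)(c1ccccc1)C(C)(C)C | intermediate
4 | tert-butyl{[(Z)-4-(chloromethoxy)-2-iodobut-2-en-1-yl]oxy}diphenylsilane | ClCOC/C=C(\I)CO[Si](c1ccccc1)(c1ccccc1)C(C)(C)C | intermediate
5 | methyl bis(2,2,2-trifluoroethyl)phosphonoacetate | COC(=O)CP(=O)(OCC(F)(F)F)OCC(F)(F)F | starting material
6 | methyl 2-[bis(2,2,2-trifluoroethoxy)phosphoryl]-3-{[(Z)-4-(tert-butyldiphenylsilyloxy)-3-iodobut-2-en-1-yl]oxy}propanoate (racemic at the phosphonate carbon) | COC(=O)C(COC/C=C(\I)CO[Si](c1ccccc1)(c1ccccc1)C(C)(C)C)P(=O)(OCC(F)(F)F)OCC(F)(F)F | intermediate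
7 | (S)-5-(trityloxymethyl)dihydrofuran-2(3H)-one | O=C1O[C@H](COC(c2ccccc2)(c2ccccc2)c2ccccc2)CC1 | starting material
8 | (3R,5S)-3-methyl-5-(trityloxymethyl)dihydrofuran-2(3H)-one (methyl trans to the side chain) | O=C1O[C@H](COC(c2ccccc2)(c2ccccc2)c2ccccc2)C[C@H]1C | intermediate
9 | (3R,5S)-3-hydroxy-3-methyl-5-(trityloxymethyl)dihydrofuran-2(3H)-one (hydroxyl trans to the side chain) | O=C1O[C@H](COC(c2ccccc2)(c2ccccc2)c2ccccc2)C[C@@]1(C)O | intermediate
10 | (2R,4S)-2,4-dihydroxy-N-methoxy-N,2-dimethyl-5-(trityloxy)pentanamide | CON(C)C(=O)[C@](C)(O)C[C@H](O)COC(c1ccccc1)(c1ccccc1)c1ccccc1 | intermediate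
11 | (2R,4S)-4-(tert-butyldimethylsilyloxy)-2-hydroxy-N-methoxy-N,2-dimethyl-5-(trityloxy)pentanamide | CON(C)C(=O)[C@](C)(O)C[C@H](O[Si](C)(C)C(C)(C)C)COC(c1ccccc1)(c1ccccc1)c1ccccc1 | intermediate
12 | ethynylmagnesium bromide | C#C[Mg]Br | starting material
13 | (4R,6S)-6-(tert-butyldimethylsilyloxy)-4-hydroxy-4-methyl-7-(trityloxy)hept-1-yn-3-one | C#CC(=O)[C@](C)(O)C[C@H](O[Si](C)(C)C(C)(C)C)COC(c1ccccc1)(c1ccccc1)c1ccccc1 | intermediate
14 | (4R,6S)-6-(tert-butyldimethylsilyloxy)-4-methyl-7-(trityloxy)hept-1-yne-3,4-diol (C3 epimers) | C#CC(O)[C@](C)(O)C[C@H](O[Si](C)(C)C(C)(C)C)COC(c1ccccc1)(c1ccccc1)c1ccccc1 | intermediate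
15 | enyne diol phosphonate: methyl 2-[bis(2,2,2-trifluoroethoxy)phosphoryl]-3-alkoxypropanoate whose alkoxy group is C6H2–C5H=C4(C15H2OTBDPS)–C3≡C2–C1H(OH)–C10(CH3)(OH)–C9H2–C8H(OTBS)–C7H2OTr; C6 cis to C3, C8 (S), C10 (R), epimers at C1 and at the phosphonate carbon | COC(=O)C(COC/C=C(CO[Si](c1ccccc1)(c1ccccc1)C(C)(C)C)\C#CC(O)[C@](C)(O)C[C@H](O[Si](C)(C)C(C)(C)C)COC(c1ccccc1)(c1ccccc1)c1ccccc1)P(=O)(OCC(F)(F)F)OCC(F)(F)F | intermediate
16 | α'-hydroxy enynone phosphonate: as 15 with C1 as ketone | COC(=O)C(COC/C=C(CO[Si](c1ccccc1)(c1ccccc1)C(C)(C)C)\C#CC(=O)[C@](C)(O)C[C@H](O[Si](C)(C)C(C)(C)C)COC(c1ccccc1)(c1ccccc1)c1ccccc1)P(=O)(OCC(F)(F)F)OCC(F)(F)F | intermediate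
17 | 3(2H)-furanone phosphonate: (R)-2-methyl-2-[(S)-2-(TBS-oxy)-3-(trityloxy)propyl]furan-3(2H)-one bearing at its 5-position (C3) the (Z)-alkenyl group C4(C15H2OTBDPS)=C5H–C6H2–O–C13H2–C11H[P(O)(OCH2CF3)2]CO2Me | COC(=O)C(COC/C=C(CO[Si](c1ccccc1)(c1ccccc1)C(C)(C)C)\C2=CC(=O)[C@@](C)(C[C@H](O[Si](C)(C)C(C)(C)C)COC(c3ccccc3)(c3ccccc3)c3ccccc3)O2)P(=O)(OCC(F)(F)F)OCC(F)(F)F | intermediate
18 | C7 primary alcohol: as 17 with CH2OH in place of CH2OTr | COC(=O)C(COC/C=C(CO[Si](c1ccccc1)(c1ccccc1)C(C)(C)C)\C2=CC(=O)[C@@](C)(C[C@H](O[Si](C)(C)C(C)(C)C)CO)O2)P(=O)(OCC(F)(F)F)OCC(F)(F)F | intermediate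
19 | C7 aldehyde (seco aldehyde phosphonate): as 18 with CHO at C7 | COC(=O)C(COC/C=C(CO[Si](c1ccccc1)(c1ccccc1)C(C)(C)C)\C2=CC(=O)[C@@](C)(C[C@H](O[Si](C)(C)C(C)(C)C)C=O)O2)P(=O)(OCC(F)(F)F)OCC(F)(F)F | intermediate
20 | thirteen-membered furanone-bridged allyl ether: ring C1–C2=C3–C4=C5–C6–O–C13–C11=C7–C8–C9–C10 with the C3–O–C10 furanone bridge; (Z)-enoate (CO2Me on C11 cis to C8), C4=C5 (Z), C8 (S)-OTBS, C10 (R), C15 OTBDPS | COC(=O)/C1=C\[C@@H](O[Si](C)(C)C(C)(C)C)C[C@@]2(C)OC(=CC2=O)/C(CO[Si](c3ccccc3)(c3ccccc3)C(C)(C)C)=C\COC1 | intermediate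
21 | ring-contracted hydroxy ester (formed as its potassium alkoxide, not isolated): ten-membered carbocycle with C6 hydroxyl, C7 bearing C11(=C13H2)CO2Me, H6 and H7 set for the trans-lactone, C8 (S)-OTBS | CC(C)(C)[Si](C)(C)O[C@H]1C[C@@]2(C)OC(=CC2=O)/C(CO[Si](c3ccccc3)(c3ccccc3)C(C)(C)C)=C\[C@@H](O)[C@@H]1C(=C)C(=O)OC | intermediate
22 | 8-O-TBS-15-O-TBDPS-8-desacylgoyazensolide (trans-fused lactone; same spatial arrangement at C6, C7, C8 and C10 as the target) | CC(C)(C)[Si](C)(C)O[C@H]1C[C@@]2(C)OC(=CC2=O)/C(CO[Si](c3ccccc3)(c3ccccc3)C(C)(C)C)=C\[C@H]2OC(=O)C(=C)[C@H]12 | intermediate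
23 | 15-O-TBDPS-8-desacylgoyazensolide (free C8 hydroxyl) | O[C@H]1C[C@@]2(C)OC(=CC2=O)/C(CO[Si](c3ccccc3)(c3ccccc3)C(C)(C)C)=C\[C@H]2OC(=O)C(=C)[C@H]12 | intermediate
24 | methacrylic anhydride | C=C(C)C(=O)OC(=O)C(C)=C | starting material
25 | 15-O-TBDPS-goyazensolide | C=C(C)C(=O)O[C@H]1C[C@@]2(C)OC(=CC2=O)/C(CO[Si](c3ccccc3)(c3ccccc3)C(C)(C)C)=C\[C@H]2OC(=O)C(=C)[C@H]12 | intermediate
26 | goyazensolide, (6R,7R,8S,10R), C4=C5 (Z) | C=C(C)C(=O)O[C@H]1C[C@@]2(C)OC(=CC2=O)/C(CO)=C\[C@H]2OC(=O)C(=C)[C@H]12 | target

**Count and risks**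

Total step count: 20. Longest linear sequence: 16 steps (7 to 26: steps 5 to 10, then 11 to 20); the west branch (1 to 6) has 4 steps.

Steps most likely to fail:

1. Step 17 (key step).
 - What may go wrong: the trienolate may bond to C7 through its α-carbon C2 in a transannular conjugate addition. It may be quenched with migration of the C4=C5 bond. It may add with poor control of the C7 face or of the C6/C7 relationship. The methoxide set free may add to the exo-methylene lactone.
 - Fallback (known chemistry, intramolecular Nozaki–Hiyama allylation): it sets out from 3 and 14 and comes back at 22. Alcohol 3 is converted with 4-methoxybenzyl trichloroacetimidate and catalytic La(OTf)3 into the (Z)-vinyl iodide 4-methoxybenzyl ether F1. F1 is joined with 14 under the conditions of step 11 to give the enyne diol F2. Oxidation as in step 12 gives the α'-hydroxy ynone F3, and cycloisomerisation as in step 13 gives the furanone F4. Detritylation as in step 14 gives the C7 alcohol F5, and oxidation as in step 15 gives the C7 aldehyde F6. A Morita–Baylis–Hillman reaction with methyl acrylate and DABCO gives the allylic alcohol F7 (C7 epimers). NBS and Me2S convert it with allylic transposition into the (Z)-2-(bromomethyl)enoate F8. DDQ removes the 4-methoxybenzyl group to give the C6 alcohol F9, and MnO2 oxidises it to the C6 enal F10. CrCl2 in THF/DMF at high dilution should then form the C6–C7 bond by addition of the γ-carbon (C7) of the allylchromium species to the aldehyde. The chromium alkoxide lactonises onto the methyl ester and should give 22; anti addition, hence the trans-fused lactone, is the usual outcome with chromium.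

2. Step 16.
 - What may go wrong: the phosphonate carbanion may lose the C6 alkoxide from C13 (E1cB), add reversibly to C5 of the dienone in a five-membered conjugate addition, give dimers, or close the ring with the wrong enoate geometry.
 - Fallback (ring-closing metathesis in place of olefination): it sets out from 17 and comes back at 20. Phosphonate 17 is olefinated with aqueous formaldehyde and K2CO3 to the 2-(alkoxymethyl)acrylate F11. Detritylation as in step 14 gives the alcohol F12 and oxidation as in step 15 gives the aldehyde F13. Wittig methylenation with Ph3P=CH2 gives the terminal alkene F14. Ring-closing metathesis of F14 with the second-generation Hoveyda–Grubbs catalyst in dilute toluene at 80 °C should close the thirteen-membered ring at C7=C11 with loss of ethylene. Under thermodynamic control the isomer with C13 trans to C8, that is 20, is expected to prevail.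

3. Step 4 (with step 3 as its preparation).
 - What may go wrong: the chloromethyl ether may hydrolyse or lose its silyl group before it is used, and the phosphonoacetate anion may be alkylated twice or on oxygen.
 - Fallback (oxa-Michael addition in place of alkylation): it sets out from 3 and 5 and comes back at 6. Phosphonoacetate 5 is condensed with paraformaldehyde (piperidinium acetate, toluene, removal of water) to methyl 2-[bis(2,2,2-trifluoroethoxy)phosphoryl]acrylate F15. Alcohol 3 is then added to F15 with a catalytic amount of PMe3 (conjugate addition of the C6 hydroxyl), which should give 6 without a chloromethyl ether.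

Further compounds
F1 | step 17 | (Z)-vinyl iodide 4-methoxybenzyl ether | COc1ccc(COC/C=C(\I)CO[Si](c2ccccc2)(c2ccccc2)C(C)(C)C)cc1
F2 | step 17 | enyne diol 4-methoxybenzyl ether (C1 epimers) | COc1ccc(COC/C=C(CO[Si](c2ccccc2)(c2ccccc2)C(C)(C)C)\C#CC(O)[C@](C)(O)C[C@H](O[Si](C)(C)C(C)(C)C)COC(c2ccccc2)(c2ccccc2)c2ccccc2)cc1
F3 | step 17 | α'-hydroxy ynone 4-methoxybenzyl ether | COc1ccc(COC/C=C(CO[Si](c2ccccc2)(c2ccccc2)C(C)(C)C)\C#CC(=O)[C@](C)(O)C[C@H](O[Si](C)(C)C(C)(C)C)COC(c2ccccc2)(c2ccccc2)c2ccccc2)cc1
F4 | step 17 | furanone with C6 4-methoxybenzyl ether and C7 trityl ether | COc1ccc(COC/C=C(CO[Si](c2ccccc2)(c2ccccc2)C(C)(C)C)\C2=CC(=O)[C@@](C)(C[C@H](O[Si](C)(C)C(C)(C)C)COC(c3ccccc3)(c3ccccc3)c3ccccc3)O2)cc1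
F5 | step 17 | C7 alcohol of the furanone 4-methoxybenzyl ether | COc1ccc(COC/C=C(CO[Si](c2ccccc2)(c2ccccc2)C(C)(C)C)\C2=CC(=O)[C@@](C)(C[C@H](O[Si](C)(C)C(C)(C)C)CO)O2)cc1
F6 | step 17 | C7 aldehyde of the furanone 4-methoxybenzyl ether | COc1ccc(COC/C=C(CO[Si](c2ccccc2)(c2ccccc2)C(C)(C)C)\C2=CC(=O)[C@@](C)(C[C@H](O[Si](C)(C)C(C)(C)C)C=O)O2)cc1
F7 | step 17 | Morita–Baylis–Hillman allylic alcohol (C7 epimers) | COc1ccc(COC/C=C(CO[Si](c2ccccc2)(c2ccccc2)C(C)(C)C)\C2=CC(=O)[C@@](C)(C[C@H](O[Si](C)(C)C(C)(C)C)C(O)C(=C)C(=O)OC)O2)cc1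
F8 | step 17 | (Z)-2-(bromomethyl)enoate with C6 4-methoxybenzyl ether | COc1ccc(COC/C=C(CO[Si](c2ccccc2)(c2ccccc2)C(C)(C)C)\C2=CC(=O)[C@@](C)(C[C@H](O[Si](C)(C)C(C)(C)C)/C=C(\CBr)C(=O)OC)O2)cc1
F9 | step 17 | C6 allylic alcohol with (Z)-2-(bromomethyl)enoate | OC/C=C(CO[Si](c1ccccc1)(c1ccccc1)C(C)(C)C)\C1=CC(=O)[C@@](C)(C[C@H](O[Si](C)(C)C(C)(C)C)/C=C(\CBr)C(=O)OC)O1
F10 | step 17 | C6 enal with (Z)-2-(bromomethyl)enoate | O=C/C=C(CO[Si](c1ccccc1)(c1ccccc1)C(C)(C)C)\C1=CC(=O)[C@@](C)(C[C@H](O[Si](C)(C)C(C)(C)C)/C=C(\CBr)C(=O)OC)O1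
F11 | step 16 | 2-(alkoxymethyl)acrylate with C7 trityl ether | C=C(COC/C=C(CO[Si](c1ccccc1)(c1ccccc1)C(C)(C)C)\C1=CC(=O)[C@@](C)(C[C@H](O[Si](C)(C)C(C)(C)C)COC(c2ccccc2)(c2ccccc2)c2ccccc2)O1)C(=O)OC
F12 | step 16 | C7 alcohol of the 2-(alkoxymethyl)acrylate | C=C(COC/C=C(CO[Si](c1ccccc1)(c1ccccc1)C(C)(C)C)\C1=CC(=O)[C@@](C)(C[C@H](O[Si](C)(C)C(C)(C)C)CO)O1)C(=O)OC
F13 | step 16 | C7 aldehyde of the 2-(alkoxymethyl)acrylate | C=C(COC/C=C(CO[Si](c1ccccc1)(c1ccccc1)C(C)(C)C)\C1=CC(=O)[C@@](C)(C[C@H](O[Si](C)(C)C(C)(C)C)C=O)O1)C(=O)OC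
F14 | step 16 | terminal alkene (metathesis diene) | C=C(COC/C=C(CO[Si](c1ccccc1)(c1ccccc1)C(C)(C)C)\C1=CC(=O)[C@@](C)(C[C@H](O[Si](C)(C)C(C)(C)C)C=C)O1)C(=O)OC
F15 | step 4 | methyl 2-[bis(2,2,2-trifluoroethoxy)phosphoryl]acrylate | C=C(C(=O)OC)P(=O)(OCC(F)(F)F)OCC(F)(F)F
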